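Count the turnovers.

| flask | substrate | partner | remark | time |
|---|---|---|---|---|
| Sunday's | 0.020 M | 0.048 M | run made earlier |  |
| Tuesday's | 0.020 M | 0.085 M | run made earlier |  |
| violet | 0.020 M | 0.0260 M |  | 4.0 min |
| grey | 0.020 M | 0.0780 M |  | 4.0 min |

| run | time / s | homo product / % | open intermediate / % | substrate / % | target / % |
|---|---|---|---|---|---|
| Sunday's | 10.0 | 0.5 | 28.5 | 70.3 | 0 |
| Sunday's | 20.0 | 1.5 | 42.0 | 57.6 | 0.1 |
| Sunday's | 30.0 | 0.2 | 48.0 | 50.9 | 3.0 |
| Sunday's | 60.0 | 2.8 | 49.8 | 40.4 | 4.5 |
| Sunday's | 120 | 6.0 | 43.3 | 33.5 | 16.6 |
| Tuesday's | 10.0 | 0 | 27.4 | 72.4 | 0 |
| Tuesday's | 30.0 | 0.7 | 47.0 | 49.6 | 2.2 |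
| Tuesday's | 60.0 | 2.4 | 47.9 | 39.3 | 9.9 |
| Tuesday's | 80.0 | 3.6 | 44.7 | 34.2 | 15.9 |
| Tuesday's | 120 | 5.5 | 36.3 | 28.5 | 28.3 |

(standard deviation of a reading: 1 percentage point)

1. which of these there is most of at the end, counted by the substrate in it, violet (homo product / open intermediate / target / substrate)
2. which of these there is most of at the end, counted by the substrate in it, grey (homo product / open intermediate / target / substrate)
3. amount of the one of these that there is most of at the end, in percent of the substrate charged, violet
4. amount of the one of these that there is most of at the end, in percent of the substrate charged, grey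

- a species is counted by the substrate in it: one homo product counts as two
- what was read earlier has a scatter of 1 percentage point, one standard deviation

1. Target appears late, then climbs on a nearly straight line. Tuesday's last two readings give target made per open intermediate standing, a pseudo-first-order constant. Divided by charged [partner], it is 0.0901 M⁻¹ s⁻¹. Sunday's last two readings give 0.0903 M⁻¹ s⁻¹, so as read, the rate follows the partner charge.

2. Tuesday's line, run back to zero target, starts at a lag of 28.7 s.

3. A turnover count sums that rate over time. The count per unit of charged [partner], the constant times the time past the lag, is 19.0 M⁻¹. Multiplied by the charge, it gives 0.495 turnovers for violet and 1.48 for grey.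

4. On the later readings, open intermediate stands at a nearly steady share of the pool of substrate and open intermediate: 56.0% on Tuesday's last reading. With homo product left aside, the pool's loss to target then has the exponent share times count. Target is reckoned at 24.2% in violet and 56.5% in grey.

5. Sunday's homo product, held at its average rate for the longer time, gives an estimate of 12.0% for violet. Violet's open intermediate is then reckoned at 35.7%, more than its reckoned target. Grey, with no homo product taken off, is reckoned at 24.4% open intermediate, less than its reckoned target.

The forecast says open intermediate at 37% for violet and target at 52% for grey, where “partner stays plentiful”.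

The flasks give open intermediate at 36.4% for violet, beside target at 23.8%, and target at 56.9% for grey.

    partner → second intermediate (k = 0.00220 s⁻¹)
    open intermediate + second intermediate → target (k = 0.700 M⁻¹ s⁻¹)
    substrate ⇌ open intermediate (K = 1.40, k = 0.0390 s⁻¹)
    substrate + open intermediate → side product (k = 0.0110 M⁻¹ s⁻¹)
    2 open intermediate → homo product (k = 0.0540 M⁻¹ s⁻¹)
    second intermediate → decomposed reagent (k = 0.00200 s⁻¹)

Violet is not at rest at 4.0 min, with 59% of its partner left. By 40.0 min, open intermediate falls to 3.99%, target reaches 72.1%, homo product 18.1%, and partner 0.509% of its charge. The straight count carried to that time, with homo product left aside, gives 5.55 turnovers and 95.5% target, more than violet holds. Grey by then shows 0% open intermediate and 91.1% target.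

The neighbour of violet charged with 0.065 M of partner counts 1.24 turnovers, so target is reckoned at 50.1%, with homo product left aside. That neighbour holds 50.2% target, more than its open intermediate at 22.4% or its substrate at 18.4%.

The earlier runs and the new flask stem from a simulated flask with constants of no real substance, and the scatter is random.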